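## Retrosynthetic overview

1. The C40 diol is cut at C11=C12 and C11'=C12' (double Wittig) into two C15 hydroxy enals and a C10 bis(phosphonium) salt.
2. The C15 enal is cut at C8–C9 into the lactol acetate of loliolide (cation at C8) and an (E)-but-2-en-2-yl trifluoroborate; C8 is the last stereocentre set.
3. The butenolide (cyclohexane ring C1–C6 fused to the oxygen ring O–C5–C6=C7–C8) is cut at C1–C6 and O–C8 to an acyclic 4-hydroxy ynoate with an isopropenyl end. A hydrogen-atom-transfer radical closure forms the cyclohexane ring first and the lactone (the later dihydrofuran) second.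
4. Feature used: in the cyclohexane ring the C3 oxygen is axial, cis to the axial C5 methyl and syn-diaxial to one methyl of C1, and C5 also carries the oxygen that bridges to C8. The C1–C6 bond (gem-dimethyl C1, sp2 C6) creates no stereocentre, so C3 and C5 are fixed in the open chain.
5. C3 comes from (S)-epichlorohydrin; C5 from a chelation-controlled alkynylation of the β-alkoxy methyl ketone.

Key step: step 7

Remark on the chemistry: the C3 oxygen is carried as a methoxymethyl ether up to the lactone (it chelates magnesium in step 6 and is inert to radicals and light in step 7) and is then exchanged for acetate; (2E,4E,6E)-2,7-dimethylocta-2,4,6-trienedial is taken as a purchasable building block.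

## Route

Step 1
Reactants: 1 (S)-epichlorohydrin; 2 isopropenylmagnesium bromide
Product: 3 (2S)-1-chloro-4-methylpent-4-en-2-ol
Conditions: CuI (10 mol%), THF, −40 to −20 °C; aq. NH4Cl
Reagents that add atoms: none
Why: Copper-catalysed Grignard opening of the epoxide at its unsubstituted carbon should give the chlorohydrin; the carbinol carbon (future C3) is not touched, so the S configuration of 1 is carried over.

Step 2
Reactants: 3 (2S)-1-chloro-4-methylpent-4-en-2-ol
Product: 4 (2S)-2-(2-methylprop-2-en-1-yl)oxirane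
Conditions: NaOH (powdered), Et2O, 0 °C to rt; distillation
Reagents that add atoms: none
Why: Intramolecular Williamson displacement of the primary chloride by the alkoxide closes the terminal epoxide without touching the stereocentre.

Step 3
Reactants: 5 2-methyl-1,3-dithiane; 4 (2S)-2-(2-methylprop-2-en-1-yl)oxirane
Product: 7 (2S)-4-methyl-1-(2-methyl-1,3-dithian-2-yl)pent-4-en-2-ol, via 2-lithio-2-methyl-1,3-dithiane 6 (not isolated)
Conditions: n-BuLi, THF, −30 to 0 °C; then 4, −30 °C to rt; aq. NH4Cl
Reagents that add atoms: none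
Why: Corey–Seebach umpolung, in which the lithiated dithiane (an acetyl anion equivalent) opens the terminal epoxide at CH2 by SN2, forms the C4–C5 bond and leaves the carbinol stereocentre untouched.

Step 4
Reactants: 7 (2S)-4-methyl-1-(2-methyl-1,3-dithian-2-yl)pent-4-en-2-ol
Product: 8 2-[(2S)-2-(methoxymethoxy)-4-methylpent-4-en-1-yl]-2-methyl-1,3-dithiane
Conditions: MeOCH2Cl, i-Pr2NEt, Bu4NI (cat.), CH2Cl2, 0 °C to rt
Reagents that add atoms: chloromethyl methyl ether, COCCl
Why: Standard O-alkylation of the secondary alcohol under amine base gives the acetal ether, chosen because it can chelate magnesium in step 6 and survives iron hydride, silane and ultraviolet light in step 7.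

Step 5
Reactants: 8 2-[(2S)-2-(methoxymethoxy)-4-methylpent-4-en-1-yl]-2-methyl-1,3-dithiane
Product: 9 (4S)-4-(methoxymethoxy)-6-methylhept-6-en-2-one
Conditions: MeI, CaCO3, MeCN/H2O (9:1), 45 °C
Reagents that add atoms: water, O
Why: Alkylative hydrolysis of the dithiane (S-methylation, then attack of water) under carbonate buffering unmasks the methyl ketone while the acetal ether and the 1,1-disubstituted alkene, both inert to MeI, are kept.

Step 6
Reactants: 9 (4S)-4-(methoxymethoxy)-6-methylhept-6-en-2-one; 10 ethyl propiolate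
Product: 12 ethyl (4R,6S)-4-hydroxy-6-(methoxymethoxy)-4,8-dimethylnon-8-en-2-ynoate, via ethyl 3-lithioprop-2-ynoate 11 (not isolated)
Conditions: 10, LiN(SiMe3)2, THF, −78 °C; 9 precomplexed with MgBr2·OEt2, CH2Cl2, −78 °C; combine at −78 °C; AcOH quench at −78 °C
Reagents that add atoms: none
Why: 1,2-Addition of the metal acetylide to the ketone held in a six-membered magnesium chelate between the carbonyl and the ether oxygen (chelation-controlled 1,3-induction) should set C5: with the methallyl arm equatorial on the chelate chair the acetylide enters axially, trans to that arm, which corresponds to the 4R,6S alcohol, and any 4-epimer is removed by chromatography.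

Step 7
Reactants: 12 ethyl (4R,6S)-4-hydroxy-6-(methoxymethoxy)-4,8-dimethylnon-8-en-2-ynoate
Product: 15 (6S,7aR)-6-(methoxymethoxy)-4,4,7a-trimethyl-5,6,7,7a-tetrahydro-1-benzofuran-2(4H)-one, via E hydroxy enoate 13 (not isolated), via Z hydroxy enoate 14 (not isolated)
Conditions: Fe(acac)3 (iron tris(acetylacetonate), trivalent iron, 30 mol%), PhSiH3, EtOH/HOCH2CH2OH (5:1), 60 °C; then solvent exchange, pyridinium p-toluenesulfonate (cat.), MeCN, hν (254 nm, quartz), rt to 40 °C
Reagents that add atoms: none
Why: The iron hydride formed from Fe(acac)3 and PhSiH3 transfers a hydrogen atom to the CH2 terminus of the isopropenyl group, the tertiary C1 radical adds to C6 (the β-carbon of the ynoate), and the α-ester vinyl radical is reduced (electron transfer from divalent iron and protonation by ethanol, or hydrogen abstraction) to the cyclohexylidene acetates 13 and 14. The closest known reaction type is the metal-hydride hydrogen-atom-transfer Giese cyclization of an alkene onto an electron-poor π-acceptor, here an alkynoate, followed by the familiar lactonization of a (Z)-γ-hydroxy enoate and E/Z photoisomerization of an enoate. The cyclohexane ring closes by 6-exo-dig radical attack (C1–C6) and the butenolide by 5-exo-trig acyl substitution of the C5 hydroxyl on the ester (O–C8). No stereocentre is created (C1 carries two methyls, C6 becomes sp2), so C3 and C5 are carried over unchanged; the chair transition state can hold the C5 methyl and the C3 ether equatorial, and the triaxial arrangement of the bicycle appears only when the lactone closes. The step needs 6-exo over 7-endo attack, secured by the polarization of the ynoate toward the nucleophilic tertiary radical at C6 and by the four-atom tether, and it needs the ester cis to the C5 oxygen: Z ester 14 lactonizes irreversibly, while E ester 13, which cannot deconjugate on irradiation because both γ-carbons (C1 and C5) are quaternary, is photoisomerized until it has drained into the lactone.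

Step 8
Reactants: 15 (6S,7aR)-6-(methoxymethoxy)-4,4,7a-trimethyl-5,6,7,7a-tetrahydro-1-benzofuran-2(4H)-one
Product: 16 (6S,7aR)-6-hydroxy-4,4,7a-trimethyl-5,6,7,7a-tetrahydro-1-benzofuran-2(4H)-one ((−)-loliolide)
Conditions: HCl (conc. aq., cat.), MeOH, 45 °C
Reagents that add atoms: none
Why: Acid-catalysed transacetalization to methanol removes the acetal ether, which would otherwise compete as an electrophile in step 13; the conjugated lactone disfavours ionization at C5, and the product is a known natural product against which C3 and C5 can be checked.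

Step 9
Reactants: 16 (6S,7aR)-6-hydroxy-4,4,7a-trimethyl-5,6,7,7a-tetrahydro-1-benzofuran-2(4H)-one
Product: 18 (6S,7aR)-4,4,7a-trimethyl-2,4,5,6,7,7a-hexahydro-1-benzofuran-2,6-diyl diacetate (both C2 anomers), via aluminium-bound lactol 17 (not isolated)
Conditions: i-Bu2AlH, CH2Cl2, −78 °C; then pyridine, DMAP, Ac2O, −78 °C to rt
Reagents that add atoms: acetic anhydride, CC(=O)OC(C)=O
Why: Reductive acetylation of a lactone: the aluminium lactolate is stable at −78 °C and is acetylated in the flask together with the C3 alkoxide, which avoids the ring-opened (Z)-hydroxy enal; the anomeric mixture is of no consequence.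

Step 10
Reactants: 19 but-2-yn-1-ol
Product: 20 (2Z)-3-(4,4,5,5-tetramethyl-1,3,2-dioxaborolan-2-yl)but-2-en-1-ol
Conditions: B2pin2, CuCl (5 mol%), PCy3 (6 mol%), NaOt-Bu (15 mol%), MeOH, toluene, rt
Reagents that add atoms: bis(pinacolato)diboron, CC1(C)OB(OC1(C)C)B1OC(C)(C)C(C)(C)O1
Why: Copper-catalysed formal hydroboration (syn borylcupration, then protonolysis with retention) places boron on the alkyne carbon remote from the hydroxymethyl group and trans to it, the geometry needed for the E C9=C10 bond.

Step 11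
Reactants: 20 (2Z)-3-(4,4,5,5-tetramethyl-1,3,2-dioxaborolan-2-yl)but-2-en-1-ol
Product: 21 (2Z)-3-(4,4,5,5-tetramethyl-1,3,2-dioxaborolan-2-yl)but-2-en-1-yl acetate
Conditions: Ac2O, pyridine, DMAP (cat.), CH2Cl2, 0 °C
Reagents that add atoms: acetic anhydride, CC(=O)OC(C)=O
Why: Simple acylation caps the hydroxyl, which would otherwise act as an oxygen nucleophile in step 13; it is done after borylation because a propargylic ester would undergo SN2' borylation.

Step 12
Reactants: 21 (2Z)-3-(4,4,5,5-tetramethyl-1,3,2-dioxaborolan-2-yl)but-2-en-1-yl acetate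
Product: 22 potassium [(2Z)-4-acetoxybut-2-en-2-yl]trifluoroborate
Conditions: KHF2 (aq.), MeOH, rt
Reagents that add atoms: potassium hydrogen difluoride, F.[F-].[K+]
Why: Exchange of the pinacol ester for fluoride gives the bench-stable trifluoroborate with the alkene geometry retained; the acetate tolerates the mildly acidic fluoride.

Step 13
Reactants: 18 (6S,7aR)-4,4,7a-trimethyl-2,4,5,6,7,7a-hexahydro-1-benzofuran-2,6-diyl diacetate; 22 potassium [(2Z)-4-acetoxybut-2-en-2-yl]trifluoroborate
Product: 23 (2E)-3-[(2R,6S,7aR)-6-acetoxy-4,4,7a-trimethyl-2,4,5,6,7,7a-hexahydro-1-benzofuran-2-yl]but-2-en-1-yl acetate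
Conditions: BF3·OEt2, CH2Cl2/MeCN, −78 to −30 °C; Et3N, then aq. NaHCO3 at −30 °C
Reagents that add atoms: none
Why: BF3·OEt2 ionizes the allylic anomeric acetate to the planar O-stabilized allyl cation and converts 22 into the alkenyldifluoroborane, which transfers its alkenyl group with retention of geometry to C8 (C6, flanked by two quaternary carbons, is shielded); C8 is set by attack anti to the axial C5 methyl, a bias that may be modest because the other face carries only the C4 methylene, so the 8S epimer is removed by chromatography.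

Step 14
Reactants: 23 (2E)-3-[(2R,6S,7aR)-6-acetoxy-4,4,7a-trimethyl-2,4,5,6,7,7a-hexahydro-1-benzofuran-2-yl]but-2-en-1-yl acetate
Product: 24 (2R,6S,7aR)-2-[(2E)-4-hydroxybut-2-en-2-yl]-4,4,7a-trimethyl-2,4,5,6,7,7a-hexahydro-1-benzofuran-6-ol
Conditions: K2CO3 (cat.), MeOH, rt
Reagents that add atoms: none
Why: Base-catalysed transesterification to methanol removes both acetates; the bis-allylic ether at C8 has no acidifying carbonyl at this stage and is stable to carbonate.

Step 15
Reactants: 24 (2R,6S,7aR)-2-[(2E)-4-hydroxybut-2-en-2-yl]-4,4,7a-trimethyl-2,4,5,6,7,7a-hexahydro-1-benzofuran-6-ol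
Product: 25 (2E)-3-[(2R,6S,7aR)-6-hydroxy-4,4,7a-trimethyl-2,4,5,6,7,7a-hexahydro-1-benzofuran-2-yl]but-2-enal
Conditions: MnO2 (activated), CH2Cl2, rt, dark
Reagents that add atoms: none
Why: MnO2 oxidizes only the allylic primary alcohol under neutral conditions, leaving the saturated C3 carbinol and the acid-labile bis-allylic ether untouched.

Step 16
Reactants: 26 (2E,4E,6E)-2,7-dimethylocta-2,4,6-trienedial
Product: 27 (2E,4E,6E)-2,7-dimethylocta-2,4,6-triene-1,8-diol
Conditions: NaBH4, MeOH/CH2Cl2, 0 °C
Reagents that add atoms: none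
Why: Borohydride reduces both conjugated aldehydes by 1,2-addition without touching the triene.

Step 17
Reactants: 27 (2E,4E,6E)-2,7-dimethylocta-2,4,6-triene-1,8-diol
Product: 28 [(2E,4E,6E)-2,7-dimethylocta-2,4,6-triene-1,8-diyl]bis(triphenylphosphonium) dibromide
Conditions: Ph3P·HBr, MeOH, rt
Reagents that add atoms: triphenylphosphine hydrobromide, Br.c1ccc(cc1)P(c1ccccc1)c1ccccc1
Why: Allylic alcohols give phosphonium salts with Ph3P·HBr through allylic cations that are captured reversibly, so phosphorus should end at the terminal carbons, where the triene stays fully conjugated.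

Step 18
Reactants: 25 (2E)-3-[(2R,6S,7aR)-6-hydroxy-4,4,7a-trimethyl-2,4,5,6,7,7a-hexahydro-1-benzofuran-2-yl]but-2-enal (two equivalents); 28 [(2E,4E,6E)-2,7-dimethylocta-2,4,6-triene-1,8-diyl]bis(triphenylphosphonium) dibromide
Product: 30 (3S,5R,8R,3'S,5'R,8'R)-5,8:5',8'-diepoxy-5,8,5',8'-tetrahydro-β,β-carotene-3,3'-diol ((8R,8'R)-auroxanthin), via C10 bis-ylide 29 (not isolated)
Conditions: NaN(SiMe3)2 (2 equiv), THF, −78 to −30 °C; then 25, −78 to 0 °C; then EtOAc, reflux, dark, argon
Reagents that add atoms: none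
Why: Double Wittig olefination of the preformed bis-ylide builds C11=C12 and C11'=C12' with no free amide or alkoxide base left to deprotonate C8, and the sterically hindered Z isomers at these positions should isomerize thermally to the all-E polyene; no stereocentre is touched.

## Compound list

1 | (S)-epichlorohydrin | C1[C@H](O1)CCl | starting material
2 | isopropenylmagnesium bromide | CC(=C)[Mg]Br | starting material
3 | (2S)-1-chloro-4-methylpent-4-en-2-ol | C=C(C)C[C@H](O)CCl | intermediate
4 | (2S)-2-(2-methylprop-2-en-1-yl)oxirane | C=C(C)C[C@H]1CO1 | intermediate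
5 | 2-methyl-1,3-dithiane | CC1SCCCS1 | starting material
6 | 2-lithio-2-methyl-1,3-dithiane | [Li]C1(C)SCCCS1 | intermediate
7 | (2S)-4-methyl-1-(2-methyl-1,3-dithian-2-yl)pent-4-en-2-ol | C=C(C)C[C@H](O)CC1(C)SCCCS1 | intermediate
8 | 2-[(2S)-2-(methoxymethoxy)-4-methylpent-4-en-1-yl]-2-methyl-1,3-dithiane | C=C(C)C[C@H](OCOC)CC1(C)SCCCS1 | intermediate
9 | (4S)-4-(methoxymethoxy)-6-methylhept-6-en-2-one | C=C(C)C[C@H](OCOC)CC(C)=O | intermediate
10 | ethyl propiolate | C#CC(=O)OCC | starting material
11 | ethyl 3-lithioprop-2-ynoate | [Li]C#CC(=O)OCC | intermediate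
12 | ethyl (4R,6S)-4-hydroxy-6-(methoxymethoxy)-4,8-dimethylnon-8-en-2-ynoate | C=C(C)C[C@H](OCOC)C[C@@](C)(O)C#CC(=O)OCC | intermediate
13 | ethyl (2E)-2-[(2R,4S)-2-hydroxy-4-(methoxymethoxy)-2,6,6-trimethylcyclohexylidene]acetate | CCOC(=O)/C=C1\C(C)(C)C[C@H](OCOC)C[C@@]1(C)O | intermediate
14 | ethyl (2Z)-2-[(2R,4S)-2-hydroxy-4-(methoxymethoxy)-2,6,6-trimethylcyclohexylidene]acetate | CCOC(=O)/C=C1/C(C)(C)C[C@H](OCOC)C[C@@]1(C)O | intermediate
15 | (6S,7aR)-6-(methoxymethoxy)-4,4,7a-trimethyl-5,6,7,7a-tetrahydro-1-benzofuran-2(4H)-one | O=C1C=C2C(C)(C)C[C@H](OCOC)C[C@@]2(C)O1 | intermediate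
16 | (6S,7aR)-6-hydroxy-4,4,7a-trimethyl-5,6,7,7a-tetrahydro-1-benzofuran-2(4H)-one ((−)-loliolide) | O=C1C=C2C(C)(C)C[C@H](O)C[C@@]2(C)O1 | intermediate
17 | (6S,7aR)-4,4,7a-trimethyl-2,4,5,6,7,7a-hexahydro-1-benzofuran-2,6-diol (lactol, present as its aluminium alkoxide) | OC1C=C2C(C)(C)C[C@H](O)C[C@@]2(C)O1 | intermediate
18 | (6S,7aR)-4,4,7a-trimethyl-2,4,5,6,7,7a-hexahydro-1-benzofuran-2,6-diyl diacetate (both C2 anomers) | CC(=O)OC1C=C2C(C)(C)C[C@H](OC(C)=O)C[C@@]2(C)O1 | intermediate
19 | but-2-yn-1-ol | CC#CCO | starting material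
20 | (2Z)-3-(4,4,5,5-tetramethyl-1,3,2-dioxaborolan-2-yl)but-2-en-1-ol | OC/C=C(\C)B1OC(C)(C)C(C)(C)O1 | intermediate
21 | (2Z)-3-(4,4,5,5-tetramethyl-1,3,2-dioxaborolan-2-yl)but-2-en-1-yl acetate | CC(=O)OC/C=C(\C)B1OC(C)(C)C(C)(C)O1 | intermediate
22 | potassium [(2Z)-4-acetoxybut-2-en-2-yl]trifluoroborate | CC(=O)OC/C=C(\C)[B-](F)(F)F.[K+] | intermediate
23 | (2E)-3-[(2R,6S,7aR)-6-acetoxy-4,4,7a-trimethyl-2,4,5,6,7,7a-hexahydro-1-benzofuran-2-yl]but-2-en-1-yl acetate | CC(=O)OC/C=C(\C)[C@H]1C=C2C(C)(C)C[C@H](OC(C)=O)C[C@@]2(C)O1 | intermediate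
24 | (2R,6S,7aR)-2-[(2E)-4-hydroxybut-2-en-2-yl]-4,4,7a-trimethyl-2,4,5,6,7,7a-hexahydro-1-benzofuran-6-ol | OC/C=C(\C)[C@H]1C=C2C(C)(C)C[C@H](O)C[C@@]2(C)O1 | intermediate
25 | (2E)-3-[(2R,6S,7aR)-6-hydroxy-4,4,7a-trimethyl-2,4,5,6,7,7a-hexahydro-1-benzofuran-2-yl]but-2-enal | O=C/C=C(\C)[C@H]1C=C2C(C)(C)C[C@H](O)C[C@@]2(C)O1 | intermediate
26 | (2E,4E,6E)-2,7-dimethylocta-2,4,6-trienedial | O=C/C(C)=C/C=C/C=C(\C)C=O | starting material
27 | (2E,4E,6E)-2,7-dimethylocta-2,4,6-triene-1,8-diol | OC/C(C)=C/C=C/C=C(\C)CO | intermediate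
28 | [(2E,4E,6E)-2,7-dimethylocta-2,4,6-triene-1,8-diyl]bis(triphenylphosphonium) dibromide | c1ccccc1[P+](c1ccccc1)(c1ccccc1)C/C(C)=C/C=C/C=C(\C)C[P+](c1ccccc1)(c1ccccc1)c1ccccc1.[Br-].[Br-] | intermediate
29 | (2E,4E,6E)-2,7-dimethylocta-2,4,6-triene-1,8-diylidenebis(triphenylphosphorane) | c1ccccc1P(c1ccccc1)(c1ccccc1)=C/C(C)=C/C=C/C=C(\C)C=P(c1ccccc1)(c1ccccc1)c1ccccc1 | intermediate
30 | (3S,5R,8R,3'S,5'R,8'R)-5,8:5',8'-diepoxy-5,8,5',8'-tetrahydro-β,β-carotene-3,3'-diol | CC(/C=C/C=C(\C)[C@H]1C=C2C(C)(C)C[C@H](O)C[C@@]2(C)O1)=C\C=C\C=C(C)\C=C\C=C(/C)[C@H]1C=C2C(C)(C)C[C@H](O)C[C@@]2(C)O1 | target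

## Step count and risks

Total step count: 18 (13 in the main line, 3 for trifluoroborate 22, 2 for salt 28).
Longest linear sequence: 13 steps (steps 1 to 9, 13, 14, 15 and 18).

Steps most likely to fail:

Step 7. The tertiary radical may be reduced before it cyclizes, the iron hydride or silane may attack the ynoate, or the E ester may isomerize too slowly, so that hydroxy ester accumulates instead of lactone. The fallback sets out from 12 and comes back at 15; it makes the lactone ring before the C1–C6 bond, so that the radical adds to an alkene whose geometry is already fixed. Semi-hydrogenation of 12 over Pd/CaCO3 poisoned with Pb(OAc)2 and quinoline gives the Z enoate, which lactonizes (pyridinium p-toluenesulfonate) to (5R)-5-[(2S)-2-(methoxymethoxy)-4-methylpent-4-en-1-yl]-5-methylfuran-2(5H)-one F1. Fe(acac)3 and PhSiH3 then bring about the 6-exo-trig Giese cyclization of the C1 radical onto C6 of the butenolide, giving the cis-fused saturated lactone (3aS,6S,7aR)-6-(methoxymethoxy)-4,4,7a-trimethylhexahydro-1-benzofuran-2(3H)-one F2. The C6=C7 bond is restored by α-selenenylation (LiN(i-Pr)2, PhSeCl, −78 °C) to (3aS,6S,7aR)-6-(methoxymethoxy)-4,4,7a-trimethyl-3-(phenylselanyl)hexahydro-1-benzofuran-2(3H)-one F3 and oxidative syn-elimination (H2O2, pyridine, CH2Cl2), which returns 15.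

Step 13. Facial selectivity at the C8 cation may be poor or inverted, and the bis-allylic C8–O bond of the product may re-ionize under the Lewis acid and epimerize C8. The C8 epimers remain separable diastereomers.

Step 6. The lithiated propiolate may decompose on warming or on transmetalation, and chelation may be incomplete, which lowers the facial selectivity at the ketone. The fallback sets out from 9 and comes back at 12; it makes the C5–C6 and C7–C8 bonds separately. Ketone 9, precomplexed with MgBr2·OEt2 in CH2Cl2 at −78 °C, is treated with ethynylmagnesium bromide, a robust nucleophile under chelation control, to give (3R,5S)-5-(methoxymethoxy)-3,7-dimethyloct-7-en-1-yn-3-ol F4. Double deprotonation (n-BuLi, 2 equiv, THF, −78 °C) and CO2 give (4R,6S)-4-hydroxy-6-(methoxymethoxy)-4,8-dimethylnon-8-en-2-ynoic acid F5, and EtI with K2CO3 in DMF gives ester 12.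

## Further compounds

F1 | step 7 | (5R)-5-[(2S)-2-(methoxymethoxy)-4-methylpent-4-en-1-yl]-5-methylfuran-2(5H)-one | C=C(C)C[C@H](OCOC)C[C@@]1(C)OC(=O)C=C1
F2 | step 7 | (3aS,6S,7aR)-6-(methoxymethoxy)-4,4,7a-trimethylhexahydro-1-benzofuran-2(3H)-one | O=C1C[C@H]2C(C)(C)C[C@H](OCOC)C[C@@]2(C)O1
F3 | step 7 | (3aS,6S,7aR)-6-(methoxymethoxy)-4,4,7a-trimethyl-3-(phenylselanyl)hexahydro-1-benzofuran-2(3H)-one | O=C1C([Se]c3ccccc3)[C@H]2C(C)(C)C[C@H](OCOC)C[C@@]2(C)O1
F4 | step 6 | (3R,5S)-5-(methoxymethoxy)-3,7-dimethyloct-7-en-1-yn-3-ol | C=C(C)C[C@H](OCOC)C[C@@](C)(O)C#C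
F5 | step 6 | (4R,6S)-4-hydroxy-6-(methoxymethoxy)-4,8-dimethylnon-8-en-2-ynoic acid | C=C(C)C[C@H](OCOC)C[C@@](C)(O)C#CC(=O)O
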